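The numbers of this flask were chosen freely; what happens was integrated by code.

The tempting mistake with this flask was to divide the partner charge by two and call that the double product, when the double product itself takes up partner and goes on to triple product.

substrate 0.050 M; partner 0.0550 M; time 10 d

1. the state of affairs at 10 d: stopped, and by what, or still going (all of the substrate has reacted / the partner has run out first / it is still moving)
2. conversion of substrate at 10 d
3. amount of mono adduct at 10 d, in percent of the substrate charged
4. amount of double product at 10 d, in percent of the substrate charged

- percentages count the substrate that a species holds: one side product counts as two
- what has gone from substrate into another species counts as reacted, even if it can come back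
- the reaction counts as stopped when no species that holds the substrate changes by six tenths of a point or more over the second half of the time
- run time (flask): 10 d

    partner + double product → triple product + by-product (k1 = 0.98 M⁻¹ h⁻¹)
    partner + mono adduct → double product + by-product (k2 = 9.8 M⁻¹ h⁻¹)
    substrate ⇌ dormant form (K3 = 17, k3 = 0.31 h⁻¹)
    substrate + mono adduct → side product (k4 = 0.34 M⁻¹ h⁻¹)
    substrate + partner → mono adduct + by-product (k5 = 5.2 M⁻¹ h⁻¹)
    mono adduct ⇌ isomer of the product (K6 = 0.48, k6 = 0.090 h⁻¹)

I carried one number, the partner budget, meaning the partner charged per substrate charged, 110 %. Suppose every partner has been taken up and the mono adduct holds little, and let e be the share of substrate standing as double or triple product. Each double product then holds two partners and each triple product 3, so the double product equals 3 times e minus the budget. This ledger puts e no lower than 36.7 %, where the double product is 0 %, and lets the double product rise to 55.0 % at most, so each point of e moves it by 3 points.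

To tighten the top I took the fork at the start, where substrate leaves for the dormant form at 0.31 h⁻¹ and meets the partner at k5[partner], which gives a share 48.0 % towards the partner. Put in as e, that gave a soft ceiling of 34.0 %, soft because a falling [partner] lowers the share while the dormant form's return raises it. The third addition is ten times slower than the second, so I expected to sit above the floor, but my hand could not raise it. The unengaged substrate, split 1 to 17 between free and dormant, gave a conversion of 97.1 %.

The forecast said the partner has run out first, with conversion 97.1 %, mono adduct 1.5 % and double product 42 %, on the ground that “The double product therefore dominates with some triple product”. That double product lies above my ceiling, and on the ledger it asks for e of 50.7 %.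

The simulation gave the partner has run out first, conversion 97.1 %, mono adduct 1.66 % and double product 27.0 %.

The double product came in below my ceiling, and the partner was the limiting reagent, with 0.028 % of it remaining. In this flask the triple product stood at 17.6 %, so e was 44.6 %, above the ledger's lowest e. In the neighbour charged with 0.093 M of partner the budget is 186 %, and 3 times its double and triple product together, less that budget, leaves 14.4 % against the 17.0 % of double product it holds.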